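**Plan**

- Retrosynthesis: the C8–O ester bond and the C3=C4 unsaturation of the pyran ring are removed first. The C5–C6 and C4a–C8a bonds are then cut together, which contracts the cyclohexenone (C4a, C5, C6, C7, C8, C8a) to a cyclobutanone (C6, C7, C8, C8a) whose C8a carries the alkyne C4a≡C5 on the ether chain C1–O2–C3–C4.
- Enabling feature: the four ring atoms C6(=O)–C7–C8–C8a hold the carbonyl and all three stereocentres, and the other two ring atoms (C4a=C5) are one two-carbon unit tied to C8a through the pyran atoms. A strained cyclobutanone can therefore take up a tethered alkyne.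
- Forward order: pyranone → photochemical cyclobutene β-lactone → cis-diol → resolution → ether with the heptenynol → dihydroxylation and oxidation to the cyclobutanone → rhodium-catalysed insertion, in which the carbocycle and the pyran ring arise together → esterification → dehydrogenation of the pyran → deprotection.
- Stereochemistry: C8/C8a cis from the cis-fused photolactone; absolute configuration from a lipase kinetic resolution; C7 from dihydroxylation anti to the C8/C8a substituents; C8a retained in the key step; the ether carbinol centre (C3) is transient.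

Key step: step 12

Remark: ring atoms are named by isochromene numbering (C1, O2, C3, C4, C4a, C5, C6, C7, C8, C8a); alcohol 11 is used as the racemate, so 13–18 and 23 are each carried as a pair of epimers at C3, a centre that becomes sp2 in step 17 (their SMILES leave it undefined).

**Route**

Step 1
Reactants: 1 5-bromo-2H-pyran-2-one
Product: 2 5-methyl-2H-pyran-2-one
Conditions: Me4Sn, Pd(PPh3)4 (5 mol %), CuI (10 mol %), DMF, 80 °C
Reagents that add atoms: tetramethylstannane, C[Sn](C)(C)C
Why: Stille coupling at the vinylic C5–Br bond (oxidative addition to zerovalent palladium, methyl transfer from tin, reductive elimination) should give the methylpyranone; no stereocentre is involved.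

Step 2
Reactants: 2 5-methyl-2H-pyran-2-one
Product: 3 rac-(1R,4R)-6-methyl-2-oxabicyclo[2.2.0]hex-5-en-3-one
Conditions: hν (300 nm, Pyrex), Et2O (0.02 M), −10 °C; solution used directly
Reagents that add atoms: none
Why: Photochemical disrotatory 4π electrocyclisation of the pyranone diene closes the C3–C6 bond and should give the strained cyclobutene-fused β-lactone, in which the ring oxygen and the carbonyl carbon are necessarily cis on the four-membered ring (the later C8–O/C8a–C1 relationship); the product is racemic.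

Step 3
Reactants: 3 rac-(1R,4R)-6-methyl-2-oxabicyclo[2.2.0]hex-5-en-3-one
Product: 4 rac-(1R,4S)-4-(hydroxymethyl)-2-methylcyclobut-2-en-1-ol
Conditions: LiAlH4, Et2O, −78 → −20 °C; Na2SO4·10H2O quench
Reagents that add atoms: none
Why: Hydride reduction of the β-lactone with acyl–oxygen cleavage should give the cis-1,3-diol without touching either stereocentre; the low temperature and the covalent aluminium alkoxide guard against electrocyclic opening of the cyclobutenol.

Step 4
Reactants: 4 rac-(1R,4S)-4-(hydroxymethyl)-2-methylcyclobut-2-en-1-ol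
Product: 6 [(1S,4R)-4-hydroxy-3-methylcyclobut-2-en-1-yl]methyl acetate, via racemic primary monoacetate 5 (not isolated)
Conditions: Burkholderia cepacia lipase (immobilised), vinyl acetate, t-BuOMe, 30 °C; stopped when about half of 5 has been acetylated a second time; chromatography
Reagents that add atoms: vinyl acetate, C=COC(C)=O
Why: Lipase-catalysed transesterification acetylates the primary hydroxyl of both enantiomers and then the secondary carbinol of only one of them (kinetic resolution); by the empirical size rule for secondary alcohols (large group = the ring carbon bearing CH2OAc, medium group = the methyl-bearing sp2 carbon) the doubly acetylated enantiomer should be the unwanted one, so that 6 remains with the configuration that becomes C8a (S) and C8 (R) of the target.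

Step 5
Reactants: 6 [(1S,4R)-4-hydroxy-3-methylcyclobut-2-en-1-yl]methyl acetate
Product: 7 [(1S,4R)-4-{[tert-butyl(dimethyl)silyl]oxy}-3-methylcyclobut-2-en-1-yl]methyl acetate
Conditions: TBSOTf, 2,6-lutidine, CH2Cl2, −78 °C
Reagents that add atoms: tert-butyldimethylsilyl trifluoromethanesulfonate, CC(C)(C)[Si](C)(C)OS(=O)(=O)C(F)(F)F
Why: Silylation of the secondary cyclobutenol without a free alkoxide installs a group that is a poor leaving group once it sits β to the cyclobutanone carbonyl; the configuration is unchanged.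

Step 6
Reactants: 7 [(1S,4R)-4-{[tert-butyl(dimethyl)silyl]oxy}-3-methylcyclobut-2-en-1-yl]methyl acetate
Product: 8 [(1S,4R)-4-{[tert-butyl(dimethyl)silyl]oxy}-3-methylcyclobut-2-en-1-yl]methanol
Conditions: K2CO3, MeOH, 0 °C
Reagents that add atoms: none
Why: Methanolysis (transesterification) of the primary acetate frees the hydroxymethyl group while the silyl ether stays.

Step 7
Reactants: 9 (2E)-but-2-enal; 10 3-bromoprop-1-yne
Product: 11 (5E)-hept-5-en-1-yn-4-ol (racemate)
Conditions: Zn dust, THF/sat. aq. NH4Cl, 0 °C → rt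
Reagents that add atoms: none
Why: Barbier propargylation: the allenylzinc bromide formed in situ adds 1,2 to the enal through an SE2' transition state and should give the homopropargylic alcohol with the (E)-propenyl group intact; the carbinol centre is left racemic because it is removed in step 17.

Step 8
Reactants: 8 [(1S,4R)-4-{[tert-butyl(dimethyl)silyl]oxy}-3-methylcyclobut-2-en-1-yl]methanol; 11 (5E)-hept-5-en-1-yn-4-ol
Product: 13 tert-butyl{[(1R,4S)-4-({[(5E)-hept-5-en-1-yn-4-yl]oxy}methyl)-2-methylcyclobut-2-en-1-yl]oxy}dimethylsilane (both epimers at the ether carbinol carbon), via primary triflate 12 (not isolated)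
Conditions: 8, Tf2O, 2,6-lutidine, CH2Cl2, −78 °C; then cannulated into 11 (3 equiv)/NaN(SiMe3)2 (2.5 equiv), THF, −78 → 0 °C
Reagents that add atoms: none
Why: Williamson etherification by SN2 displacement of a primary triflate by the sodium alkoxide of 11 at low temperature (the amide base forms the alkoxide and not the acetylide, and one equivalent of alkoxide neutralises the lutidinium salt); the ring stereocentres are not involved.

Step 9
Reactants: 13 tert-butyl{[(1R,4S)-4-({[(5E)-hept-5-en-1-yn-4-yl]oxy}methyl)-2-methylcyclobut-2-en-1-yl]oxy}dimethylsilane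
Product: 14 (1R,2R,3R,4R)-4-{[tert-butyl(dimethyl)silyl]oxy}-3-({[(5E)-hept-5-en-1-yn-4-yl]oxy}methyl)-1-methylcyclobutane-1,2-diol
Conditions: OsO4 (2 mol %), NMO (1.2 equiv), acetone/H2O, 0 °C; stopped at consumption of 13
Reagents that add atoms: osmium tetroxide, O=[Os](=O)(=O)=O; N-methylmorpholine N-oxide, C[N+]1([O-])CCOCC1
Why: Catalytic syn-dihydroxylation is expected to take the strained, trisubstituted cyclobutene in preference to the unstrained trans-disubstituted propenyl group and the alkyne, and to occur on the ring face anti to the cis OTBS and CH2OR groups; this sets the tertiary C7 carbinol trans to the C8 oxygen.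

Step 10
Reactants: 14 (1R,2R,3R,4R)-4-{[tert-butyl(dimethyl)silyl]oxy}-3-({[(5E)-hept-5-en-1-yn-4-yl]oxy}methyl)-1-methylcyclobutane-1,2-diol
Product: 15 (2S,3R,4S)-3-{[tert-butyl(dimethyl)silyl]oxy}-4-({[(5E)-hept-5-en-1-yn-4-yl]oxy}methyl)-2-hydroxy-2-methylcyclobutan-1-one
Conditions: IBX, DMSO, rt
Reagents that add atoms: none
Why: IBX oxidises the secondary alcohol of a 1,2-diol to the ketone without C–C cleavage and cannot oxidise the tertiary one; the neutral conditions spare the β-silyloxy cyclobutanone and no stereocentre changes.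

Step 11
Reactants: 15 (2S,3R,4S)-3-{[tert-butyl(dimethyl)silyl]oxy}-4-({[(5E)-hept-5-en-1-yn-4-yl]oxy}methyl)-2-hydroxy-2-methylcyclobutan-1-one
Product: 16 (2S,3R,4S)-3-{[tert-butyl(dimethyl)silyl]oxy}-4-({[(5E)-hept-5-en-1-yn-4-yl]oxy}methyl)-2-methyl-2-[(triethylsilyl)oxy]cyclobutan-1-one
Conditions: TESOTf, 2,6-lutidine, CH2Cl2, −78 °C
Reagents that add atoms: triethylsilyl trifluoromethanesulfonate, CC[Si](CC)(CC)OS(=O)(=O)C(F)(F)F
Why: Silylation of the tertiary α-hydroxyl blocks α-ketol rearrangement and O–H interference in the next step; the configuration is unchanged.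

Step 12
Reactants: 16 (2S,3R,4S)-3-{[tert-butyl(dimethyl)silyl]oxy}-4-({[(5E)-hept-5-en-1-yn-4-yl]oxy}methyl)-2-methyl-2-[(triethylsilyl)oxy]cyclobutan-1-one
Product: 17 (7S,8R,8aS)-8-{[tert-butyl(dimethyl)silyl]oxy}-7-methyl-3-[(1E)-prop-1-en-1-yl]-7-[(triethylsilyl)oxy]-1,3,4,7,8,8a-hexahydro-6H-isochromen-6-one
Conditions: [RhCl(cod)]2 (5 mol %; cod = 1,5-cyclooctadiene), PMe2Ph (12 mol %), 1,4-dioxane, 110 °C, sealed tube
Reagents that add atoms: none
Why: The monovalent rhodium centre, held by the tethered alkyne, adds oxidatively into the strained acyl C6–C8a bond to give a five-membered rhodacycle; the alkyne then inserts into the Rh–C8a bond, which forms C4a–C8a and closes the pyran ring in a 6-exo-dig sense, and acyl–vinyl reductive elimination from the resulting seven-membered rhodacycle forms C5–C6, so the cyclohexenone arises by a formal [4+2] two-carbon expansion of the four-membered ring. The closest known reaction type is the rhodium-catalysed intramolecular "cut-and-sew" carboacylation of cyclobutanones that carry an alkyne on a chain at the α-carbon, which gives fused cyclohexenones. No stereocentre is created: C8a keeps its configuration because oxidative addition, migratory insertion and reductive elimination all proceed with retention at carbon, C7 and C8 are not touched, and the two C3 epimers should react alike. The step needs cleavage of C6–C8a and not of C6–C7, which the chelating tether on C8a and the fully substituted, silyloxy-shielded C7 secure, and the regiochemistry (terminal alkyne carbon to the acyl carbon) is fixed by the length of the tether. The alkyne must react in preference to the trans-disubstituted propenyl group, which is expected because alkynes bind and insert much faster than internal alkenes, and β-silyloxy elimination from C8 is disfavoured because the C8–O bond cannot become syn-coplanar with Rh–C8a inside the five-membered metallacycle. Release of the four-ring strain drives the sequence.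

Step 13
Reactants: 17 (7S,8R,8aS)-8-{[tert-butyl(dimethyl)silyl]oxy}-7-methyl-3-[(1E)-prop-1-en-1-yl]-7-[(triethylsilyl)oxy]-1,3,4,7,8,8a-hexahydro-6H-isochromen-6-one
Product: 18 (7S,8R,8aS)-7,8-dihydroxy-7-methyl-3-[(1E)-prop-1-en-1-yl]-1,3,4,7,8,8a-hexahydro-6H-isochromen-6-one
Conditions: HF·pyridine, pyridine, THF, 0 °C → rt
Reagents that add atoms: none
Why: Fluoride-mediated cleavage of both silyl ethers under buffered, weakly acidic conditions avoids enolate chemistry of the enone; the configuration is retained.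

Step 14
Reactants: 19 methyl 2,4-dihydroxy-6-methylbenzoate
Product: 20 methyl 2,4-bis(methoxymethoxy)-6-methylbenzoate
Conditions: NaH, MOMCl, DMF, 0 °C → rt
Reagents that add atoms: chloromethyl methyl ether, COCCl
Why: O-alkylation of both phenoxides (including the hydrogen-bonded ortho one) gives acetal protecting groups that are stable to base and to DDQ and are removed by mild acid.

Step 15
Reactants: 20 methyl 2,4-bis(methoxymethoxy)-6-methylbenzoate
Product: 21 2,4-bis(methoxymethoxy)-6-methylbenzoic acid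
Conditions: KOH, MeOH/H2O, 70 °C; then aq. HCl to pH 4 at 0 °C
Reagents that add atoms: potassium hydroxide, [K+].[OH-]
Why: Saponification of the hindered methyl ester, with cold and brief acidification so that the methoxymethyl ethers survive.

Step 16
Reactants: 18 (7S,8R,8aS)-7,8-dihydroxy-7-methyl-3-[(1E)-prop-1-en-1-yl]-1,3,4,7,8,8a-hexahydro-6H-isochromen-6-one; 21 2,4-bis(methoxymethoxy)-6-methylbenzoic acid
Product: 23 (7S,8R,8aS)-7-hydroxy-7-methyl-6-oxo-3-[(1E)-prop-1-en-1-yl]-3,4,6,7,8,8a-hexahydro-1H-isochromen-8-yl 2,4-bis(methoxymethoxy)-6-methylbenzoate, via acid chloride 22 (not isolated)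
Conditions: 21, 1-chloro-N,N,2-trimethylprop-1-en-1-amine, CH2Cl2, 0 °C → rt; then 18, DMAP, Et3N, CH2Cl2, 0 → 35 °C
Reagents that add atoms: none
Why: DMAP-catalysed acylation by the aroyl chloride (made under neutral conditions that spare the methoxymethyl ethers) should take only the secondary C8 hydroxyl, because the tertiary C7 hydroxyl is too hindered; O-acylation leaves the C8 configuration unchanged.

Step 17
Reactants: 23 (7S,8R,8aS)-7-hydroxy-7-methyl-6-oxo-3-[(1E)-prop-1-en-1-yl]-3,4,6,7,8,8a-hexahydro-1H-isochromen-8-yl 2,4-bis(methoxymethoxy)-6-methylbenzoate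
Product: 24 (7S,8R,8aS)-7-hydroxy-7-methyl-6-oxo-3-[(1E)-prop-1-en-1-yl]-6,7,8,8a-tetrahydro-1H-isochromen-8-yl 2,4-bis(methoxymethoxy)-6-methylbenzoate
Conditions: DDQ (1.3 equiv), 2,6-dichloropyridine, ClCH2CH2Cl, rt → 40 °C
Reagents that add atoms: none
Why: DDQ dehydrogenation: hydride abstraction from C3–H (the only C–H that is both allylic and α to oxygen) should give an oxocarbenium ion that loses the C4 proton (γ to the enone) to form the fully conjugated dienol ether–dienone, which removes the C3 stereocentre so that both epimers converge; C7, C8 and C8a are untouched.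

Step 18
Reactants: 24 (7S,8R,8aS)-7-hydroxy-7-methyl-6-oxo-3-[(1E)-prop-1-en-1-yl]-6,7,8,8a-tetrahydro-1H-isochromen-8-yl 2,4-bis(methoxymethoxy)-6-methylbenzoate
Product: 25 (7S,8R,8aS)-7-hydroxy-7-methyl-6-oxo-3-[(1E)-prop-1-en-1-yl]-6,7,8,8a-tetrahydro-1H-isochromen-8-yl 2,4-dihydroxy-6-methylbenzoate
Conditions: CF3CO2H/CH2Cl2 (1:10), H2O (5 equiv), 0 °C → rt; aq. NaHCO3 work-up
Reagents that add atoms: none
Why: Acid-catalysed hydrolysis of the two aryl methoxymethyl acetals (the ortho one assisted by the ester carbonyl) should free the resorcinol hydroxyls under conditions that the hindered ester, the α-ketol and the vinylogous ester chromophore tolerate; no stereocentre is affected.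

**Compound list**

1 | 5-bromo-2H-pyran-2-one | O=C1C=CC(Br)=CO1 | starting material
2 | 5-methyl-2H-pyran-2-one | O=C1C=CC(C)=CO1 | intermediate
3 | rac-(1R,4R)-6-methyl-2-oxabicyclo[2.2.0]hex-5-en-3-one (cis-fused; both enantiomers) | C1=C(C)[C@H](OC2=O)[C@@H]12.C1=C(C)[C@@H](OC2=O)[C@H]12 | intermediate
4 | rac-(1R,4S)-4-(hydroxymethyl)-2-methylcyclobut-2-en-1-ol (cis; both enantiomers) | C1=C(C)[C@H](O)[C@@H]1CO.C1=C(C)[C@@H](O)[C@H]1CO | intermediate
5 | rac-[(1S,4R)-4-hydroxy-3-methylcyclobut-2-en-1-yl]methyl acetate (both enantiomers) | C1=C(C)[C@H](O)[C@@H]1COC(C)=O.C1=C(C)[C@@H](O)[C@H]1COC(C)=O | intermediate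
6 | [(1S,4R)-4-hydroxy-3-methylcyclobut-2-en-1-yl]methyl acetate | C1=C(C)[C@H](O)[C@@H]1COC(C)=O | intermediate
7 | [(1S,4R)-4-{[tert-butyl(dimethyl)silyl]oxy}-3-methylcyclobut-2-en-1-yl]methyl acetate | C1=C(C)[C@H](O[Si](C)(C)C(C)(C)C)[C@@H]1COC(C)=O | intermediate
8 | [(1S,4R)-4-{[tert-butyl(dimethyl)silyl]oxy}-3-methylcyclobut-2-en-1-yl]methanol | C1=C(C)[C@H](O[Si](C)(C)C(C)(C)C)[C@@H]1CO | intermediate
9 | (2E)-but-2-enal | C/C=C/C=O | starting material
10 | 3-bromoprop-1-yne | C#CCBr | starting material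
11 | (5E)-hept-5-en-1-yn-4-ol (racemate) | C/C=C/C(O)CC#C | intermediate
12 | [(1S,4R)-4-{[tert-butyl(dimethyl)silyl]oxy}-3-methylcyclobut-2-en-1-yl]methyl trifluoromethanesulfonate | C1=C(C)[C@H](O[Si](C)(C)C(C)(C)C)[C@@H]1COS(=O)(=O)C(F)(F)F | intermediate
13 | tert-butyl{[(1R,4S)-4-({[(5E)-hept-5-en-1-yn-4-yl]oxy}methyl)-2-methylcyclobut-2-en-1-yl]oxy}dimethylsilane (both epimers at the ether carbinol carbon) | C1=C(C)[C@H](O[Si](C)(C)C(C)(C)C)[C@@H]1COC(/C=C/C)CC#C | intermediate
14 | (1R,2R,3R,4R)-4-{[tert-butyl(dimethyl)silyl]oxy}-3-({[(5E)-hept-5-en-1-yn-4-yl]oxy}methyl)-1-methylcyclobutane-1,2-diol | O[C@H]1[C@@](C)(O)[C@H](O[Si](C)(C)C(C)(C)C)[C@@H]1COC(/C=C/C)CC#C | intermediate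
15 | (2S,3R,4S)-3-{[tert-butyl(dimethyl)silyl]oxy}-4-({[(5E)-hept-5-en-1-yn-4-yl]oxy}methyl)-2-hydroxy-2-methylcyclobutan-1-one | O=C1[C@@](C)(O)[C@H](O[Si](C)(C)C(C)(C)C)[C@@H]1COC(/C=C/C)CC#C | intermediate
16 | (2S,3R,4S)-3-{[tert-butyl(dimethyl)silyl]oxy}-4-({[(5E)-hept-5-en-1-yn-4-yl]oxy}methyl)-2-methyl-2-[(triethylsilyl)oxy]cyclobutan-1-one | O=C1[C@@](C)(O[Si](CC)(CC)CC)[C@H](O[Si](C)(C)C(C)(C)C)[C@@H]1COC(/C=C/C)CC#C | intermediate
17 | (7S,8R,8aS)-8-{[tert-butyl(dimethyl)silyl]oxy}-7-methyl-3-[(1E)-prop-1-en-1-yl]-7-[(triethylsilyl)oxy]-1,3,4,7,8,8a-hexahydro-6H-isochromen-6-one | C/C=C/C1CC2=CC(=O)[C@@](C)(O[Si](CC)(CC)CC)[C@H](O[Si](C)(C)C(C)(C)C)[C@@H]2CO1 | intermediate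
18 | (7S,8R,8aS)-7,8-dihydroxy-7-methyl-3-[(1E)-prop-1-en-1-yl]-1,3,4,7,8,8a-hexahydro-6H-isochromen-6-one | C/C=C/C1CC2=CC(=O)[C@@](C)(O)[C@H](O)[C@@H]2CO1 | intermediate
19 | methyl 2,4-dihydroxy-6-methylbenzoate | COC(=O)c1c(C)cc(O)cc1O | starting material
20 | methyl 2,4-bis(methoxymethoxy)-6-methylbenzoate | COCOc1cc(C)c(C(=O)OC)c(OCOC)c1 | intermediate
21 | 2,4-bis(methoxymethoxy)-6-methylbenzoic acid | COCOc1cc(C)c(C(=O)O)c(OCOC)c1 | intermediate
22 | 2,4-bis(methoxymethoxy)-6-methylbenzoyl chloride | COCOc1cc(C)c(C(Cl)=O)c(OCOC)c1 | intermediate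
23 | (7S,8R,8aS)-7-hydroxy-7-methyl-6-oxo-3-[(1E)-prop-1-en-1-yl]-3,4,6,7,8,8a-hexahydro-1H-isochromen-8-yl 2,4-bis(methoxymethoxy)-6-methylbenzoate | C/C=C/C1CC2=CC(=O)[C@@](C)(O)[C@H](OC(=O)c3c(C)cc(OCOC)cc3OCOC)[C@@H]2CO1 | intermediate
24 | (7S,8R,8aS)-7-hydroxy-7-methyl-6-oxo-3-[(1E)-prop-1-en-1-yl]-6,7,8,8a-tetrahydro-1H-isochromen-8-yl 2,4-bis(methoxymethoxy)-6-methylbenzoate | C/C=C/C1=CC2=CC(=O)[C@@](C)(O)[C@H](OC(=O)c3c(C)cc(OCOC)cc3OCOC)[C@@H]2CO1 | intermediate
25 | (7S,8R,8aS)-7-hydroxy-7-methyl-6-oxo-3-[(1E)-prop-1-en-1-yl]-6,7,8,8a-tetrahydro-1H-isochromen-8-yl 2,4-dihydroxy-6-methylbenzoate | C/C=C/C1=CC2=CC(=O)[C@@](C)(O)[C@H](OC(=O)c3c(C)cc(O)cc3O)[C@@H]2CO1 | target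

**Step count**

Total: 18 steps. Longest linear sequence: 15 steps (steps 1–6, 8–13 and 16–18, from 1 to 25).

**Steps most likely to fail**

Step 12. The rhodium may add into the other acyl bond (C6–C7), the rhodacycle may lose carbon monoxide at the temperature needed, or the terminal alkyne may be diverted into vinylidene or oligomerisation chemistry before it inserts. The fallback sets out from 16 and returns at 17. Semihydrogenation of the alkyne over lead-poisoned Pd/CaCO3 with quinoline (H2, EtOAc) should give the terminal alkene (2S,3R,4S)-3-{[tert-butyl(dimethyl)silyl]oxy}-4-({[(5E)-hepta-1,5-dien-4-yl]oxy}methyl)-2-methyl-2-[(triethylsilyl)oxy]cyclobutan-1-one F1. The olefin variant of the carboacylation, which runs at much lower temperature ([Rh(cod)2]BF4 with the matched enantiomer of DTBM-segphos, 1,4-dioxane, 25–60 °C), should then give the saturated fused ketone (7S,8R,8aS)-8-{[tert-butyl(dimethyl)silyl]oxy}-7-methyl-3-[(1E)-prop-1-en-1-yl]-7-[(triethylsilyl)oxy]octahydro-6H-isochromen-6-one F2. Dehydrogenation of its only α-methylene (IBX, DMSO, 70 °C) introduces the C4a=C5 bond and gives 17.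

Step 8. The alkoxide may act as a base and eliminate the triflate towards the allylic ring C–H, or attack at sulfur and return 8. The fallback sets out from 8 and returns at 13 without any SN2 step. Silylation (TMSCl, imidazole, CH2Cl2) gives tert-butyl{[(1R,4S)-2-methyl-4-{[(trimethylsilyl)oxy]methyl}cyclobut-2-en-1-yl]oxy}dimethylsilane F3. A three-component, silyl-modified Sakurai-type condensation of F3 with aldehyde 9 and tributyl(propa-1,2-dien-1-yl)stannane (TMSOTf cat., CH2Cl2, −78 °C) builds the oxocarbenium ion of 9 on the ether oxygen and traps it at carbon by SE2' propargylation, which gives 13.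

Step 17. Hydride abstraction may be unselective, the electron-rich product may be oxidised further, or the oxocarbenium ion may be captured by the hydroquinone instead of losing a proton. The fallback sets out from 17 and returns at 24, so the unsaturation is introduced by enolate chemistry before the ester is in place. γ-Enolisation (TMSOTf, Et3N, CH2Cl2, 0 °C) should give the extended silyl dienol ether {[(7S,8R,8aS)-8-{[tert-butyl(dimethyl)silyl]oxy}-7-methyl-3-[(1E)-prop-1-en-1-yl]-7-[(triethylsilyl)oxy]-3,7,8,8a-tetrahydro-1H-isochromen-6-yl]oxy}trimethylsilane F4. Saegusa–Ito oxidation (Pd(OAc)2, MeCN, rt; β-hydride loss from C3) gives the trienone (7S,8R,8aS)-8-{[tert-butyl(dimethyl)silyl]oxy}-7-methyl-3-[(1E)-prop-1-en-1-yl]-7-[(triethylsilyl)oxy]-1,7,8,8a-tetrahydro-6H-isochromen-6-one F5. HF·pyridine gives (7S,8R,8aS)-7,8-dihydroxy-7-methyl-3-[(1E)-prop-1-en-1-yl]-1,7,8,8a-tetrahydro-6H-isochromen-6-one F6, and acylation of F6 with 22 under the conditions of step 16 gives 24.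

Further compounds
F1 | step 12 | (2S,3R,4S)-3-{[tert-butyl(dimethyl)silyl]oxy}-4-({[(5E)-hepta-1,5-dien-4-yl]oxy}methyl)-2-methyl-2-[(triethylsilyl)oxy]cyclobutan-1-one | O=C1[C@@](C)(O[Si](CC)(CC)CC)[C@H](O[Si](C)(C)C(C)(C)C)[C@@H]1COC(/C=C/C)CC=C
F2 | step 12 | (7S,8R,8aS)-8-{[tert-butyl(dimethyl)silyl]oxy}-7-methyl-3-[(1E)-prop-1-en-1-yl]-7-[(triethylsilyl)oxy]octahydro-6H-isochromen-6-one (C3 and C4a undefined) | C/C=C/C1CC2CC(=O)[C@@](C)(O[Si](CC)(CC)CC)[C@H](O[Si](C)(C)C(C)(C)C)[C@@H]2CO1
F3 | step 8 | tert-butyl{[(1R,4S)-2-methyl-4-{[(trimethylsilyl)oxy]methyl}cyclobut-2-en-1-yl]oxy}dimethylsilane | C1=C(C)[C@H](O[Si](C)(C)C(C)(C)C)[C@@H]1CO[Si](C)(C)C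
F4 | step 17 | {[(7S,8R,8aS)-8-{[tert-butyl(dimethyl)silyl]oxy}-7-methyl-3-[(1E)-prop-1-en-1-yl]-7-[(triethylsilyl)oxy]-3,7,8,8a-tetrahydro-1H-isochromen-6-yl]oxy}trimethylsilane | C/C=C/C1C=C2C=C(O[Si](C)(C)C)[C@@](C)(O[Si](CC)(CC)CC)[C@H](O[Si](C)(C)C(C)(C)C)[C@@H]2CO1
F5 | step 17 | (7S,8R,8aS)-8-{[tert-butyl(dimethyl)silyl]oxy}-7-methyl-3-[(1E)-prop-1-en-1-yl]-7-[(triethylsilyl)oxy]-1,7,8,8a-tetrahydro-6H-isochromen-6-one | C/C=C/C1=CC2=CC(=O)[C@@](C)(O[Si](CC)(CC)CC)[C@H](O[Si](C)(C)C(C)(C)C)[C@@H]2CO1
F6 | step 17 | (7S,8R,8aS)-7,8-dihydroxy-7-methyl-3-[(1E)-prop-1-en-1-yl]-1,7,8,8a-tetrahydro-6H-isochromen-6-one | C/C=C/C1=CC2=CC(=O)[C@@](C)(O)[C@H](O)[C@@H]2CO1
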